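## Retrosynthetic overview

1. The target is reached by opening one lactone of a C2-symmetric bis(chromanone γ-lactone), the seco-acid/lactone pair of the post-retro-Dieckmann branch of the secalonic acid pathway.
2. Both pyranone rings and both quaternary C2 centres come from one two-directional double phenol oxa-Michael closure (the biosynthetic ring closure) of a biaryl bis(aroylacrylate), made in the same flask by double Wittig olefination of an enantiopure α-keto ester γ-lactone.
3. The biaryl bis-ylide comes from 2,6-dihydroxyacetophenone: iodination, homocoupling, a ketal bridge across the 2,2'-diol (only the phenols para to the axis stay free, which fixes the 6,6' linkage), then α-bromination/PPh3.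
4. The keto ester lactone comes from 4-methylbutenolide and methyl glyoxylate: asymmetric vinylogous aldol (C–O centre), cis-hydrogenation (C–Me centre), oxidation.
5. Ring order: biaryl bond and temporary dioxepine → stereocentres on the preformed five-membered lactones → both pyranone rings at once → one lactone opened last.

Assumption: the biaryl axis has only two ortho substituents and rotates freely, so no axial descriptor is set.
Assumption: in step 6 the (R,R)-ligand is taken to give the (R) ring carbinol carbon; if the sense is opposite, the (S,S)-ligand is used.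

## Route

Step 1
Reactants: 1 1-(2,6-dihydroxyphenyl)ethan-1-one; 2 N-iodosuccinimide
Product: 3 1-(2,6-dihydroxy-3-iodophenyl)ethan-1-one
Conditions: NIS (1.0 equiv), MeCN, 0 °C
Reagents that add atoms: N-iodosuccinimide (2), O=C1CCC(=O)N1I
Why: Electrophilic aromatic iodination; the two activated positions of the symmetrical resorcinol ketone are equivalent, so mono-iodination can give only one regioisomer and no stereocentre is formed.

Step 2
Reactants: 3 1-(2,6-dihydroxy-3-iodophenyl)ethan-1-one (two molecules)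
Product: 5 1,1'-(2,2',4,4'-tetrahydroxy-[1,1'-biphenyl]-3,3'-diyl)di(ethan-1-one), via aryl pinacol boronate 4 (not isolated)
Conditions: Pd(OAc)2 (5 mol%), SPhos (10 mol%), B2pin2 (0.55 equiv), aq. K3PO4, dioxane, 80 °C
Reagents that add atoms: none
Why: One-pot Miyaura borylation/Suzuki–Miyaura homocoupling, in which half of the iodide is borylated in situ and couples with the rest under aqueous phosphate that tolerates free phenols, giving the symmetrical biaryl without any stereo-element.

Step 3
Reactants: 5 1,1'-(2,2',4,4'-tetrahydroxy-[1,1'-biphenyl]-3,3'-diyl)di(ethan-1-one); 6 2,2-dimethoxypropane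
Product: 7 1,1'-(3,9-dihydroxy-6,6-dimethyldibenzo[d,f][1,3]dioxepine-4,8-diyl)di(ethan-1-one)
Conditions: 2,2-dimethoxypropane (3 equiv), TsOH·H2O (5 mol%), PhMe, 80 °C, 4 Å sieves
Reagents that add atoms: 2,2-dimethoxypropane (6), COC(C)(C)OC
Why: Acid-catalysed transketalisation under thermodynamic control; only the two phenols flanking the biaryl bond can close a seven-membered cyclic ketal, so they are masked selectively and the two phenols para to the axis remain free for the later ring closure.

Step 4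
Reactants: 7 1,1'-(3,9-dihydroxy-6,6-dimethyldibenzo[d,f][1,3]dioxepine-4,8-diyl)di(ethan-1-one); 8 triphenylphosphine
Product: 11 1,1'-(3,9-dihydroxy-6,6-dimethyldibenzo[d,f][1,3]dioxepine-4,8-diyl)bis[2-(triphenyl-λ5-phosphanylidene)ethan-1-one], via bis(bromomethyl ketone) 9 (not isolated), via bis(phosphonium bromide) 10 (not isolated)
Conditions: CuBr2 (4.2 equiv), EtOAc/CHCl3, reflux; then PPh3 (2.2 equiv), PhMe, rt; then aq. NaHCO3, CH2Cl2
Reagents that add atoms: triphenylphosphine (8), c1ccc(cc1)P(c1ccccc1)c1ccccc1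
Why: King α-bromination of the aryl methyl ketones with CuBr2, SN2 quaternisation of PPh3 and bicarbonate deprotonation give the carbonyl-stabilised Wittig bis-ylide, whose chelated phenols are less acidic than the phosphonium salt and stay protonated; no stereocentre is involved.

Step 5
Reactants: 12 4-methylfuran-2(5H)-one; 13 trimethylsilyl trifluoromethanesulfonate
Product: 14 trimethyl[(4-methylfuran-2-yl)oxy]silane
Conditions: TMSOTf (1.1 equiv), Et3N (1.3 equiv), Et2O, 0 °C
Reagents that add atoms: trimethylsilyl trifluoromethanesulfonate (13), C[Si](C)(C)OS(=O)(=O)C(F)(F)F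
Why: Soft enolisation and O-silylation of the butenolide give the aromatic 2-silyloxyfuran (vinylogous enol silane formation).

Step 6
Reactants: 14 trimethyl[(4-methylfuran-2-yl)oxy]silane; 15 methyl glyoxylate
Product: 17 methyl (2R)-2-hydroxy-2-[(2R)-3-methyl-5-oxo-2,5-dihydrofuran-2-yl]acetate, via aldol trimethylsilyl ether 16 (not isolated)
Conditions: [Cu((R,R)-t-Bu-box)](OTf)2 (10 mol%), THF, −78 °C; then 1 M HCl
Reagents that add atoms: none
Why: Catalytic enantioselective vinylogous Mukaiyama aldol reaction; the bis(oxazoline) copper Lewis acid chelates the glyoxylate and exposes one aldehyde face to the γ-carbon of the silyloxyfuran, which sets the ring C–O stereocentre as (R) in the anti adduct (the minor syn isomer is removed by chromatography and the side-chain carbinol is oxidised away in step 8).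

Step 7
Reactants: 17 methyl (2R)-2-hydroxy-2-[(2R)-3-methyl-5-oxo-2,5-dihydrofuran-2-yl]acetate
Product: 18 methyl (2R)-2-hydroxy-2-[(2R,3S)-3-methyl-5-oxooxolan-2-yl]acetate
Conditions: H2 (1 atm), Pd/C, EtOAc, rt
Reagents that add atoms: none
Why: Heterogeneous syn-hydrogenation; hydrogen is delivered to the butenolide face opposite the ring substituent, so the methyl group ends up cis to the side chain and the new centre is (3S).

Step 8
Reactants: 18 methyl (2R)-2-hydroxy-2-[(2R,3S)-3-methyl-5-oxooxolan-2-yl]acetate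
Product: 19 methyl 2-[(2R,3S)-3-methyl-5-oxooxolan-2-yl]-2-oxoacetate
Conditions: Dess–Martin periodinane (1.2 equiv), CH2Cl2, 0 °C → rt
Reagents that add atoms: none
Why: Dess–Martin oxidation of the α-hydroxy ester to the α-keto ester under neutral, non-enolising conditions, so the adjacent lactone stereocentre is kept.

Step 9
Reactants: 11 1,1'-(3,9-dihydroxy-6,6-dimethyldibenzo[d,f][1,3]dioxepine-4,8-diyl)bis[2-(triphenyl-λ5-phosphanylidene)ethan-1-one]; 19 methyl 2-[(2R,3S)-3-methyl-5-oxooxolan-2-yl]-2-oxoacetate (2.4 equiv)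
Product: 22 dimethyl (2S,2'S)-5,5'-dihydroxy-2,2'-bis[(2R,3S)-3-methyl-5-oxooxolan-2-yl]-4,4'-dioxo-[6,6'-bichromane]-2,2'-dicarboxylate, via bis(aroylacrylate) 20 (not isolated), via ketal-bridged bis(chromanone lactone) 21 (not isolated)
Conditions: PhMe, 60 °C; then Et3N (0.3 equiv), −20 → 0 °C; then TFA/H2O (9:1), 40 °C
Reagents that add atoms: none
Why: Proposed new method: double Wittig olefination of the α-keto ester by the neutral carbonyl-stabilised bis-ylide (too weak a base to epimerise 19) gives the bis(aroylacrylate), whose two free chelated phenols then add in a base-triggered 6-endo oxa-Michael reaction to the enone β-carbons, the ring closure of the biosynthesis and closest in known chemistry to the 2'-hydroxychalcone-to-flavanone and 3-(2-hydroxybenzoyl)acrylate-to-chromanone-2-carboxylate cyclisations, each quaternary C2 being set as (S) by polar Felkin–Anh attack anti to the lactone C–O bond in the A(1,3)-minimised conformer (carbinol H eclipsing the enone), after which aqueous TFA hydrolyses the aryl ketal.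

Step 10
Reactants: 22 dimethyl (2S,2'S)-5,5'-dihydroxy-2,2'-bis[(2R,3S)-3-methyl-5-oxooxolan-2-yl]-4,4'-dioxo-[6,6'-bichromane]-2,2'-dicarboxylate; 23 lithium hydroxide
Product: 24 (3S,4R)-4-hydroxy-4-[(2S)-5-hydroxy-6-{(2S)-5-hydroxy-2-(methoxycarbonyl)-2-[(2R,3S)-3-methyl-5-oxooxolan-2-yl]-4-oxochroman-6-yl}-2-(methoxycarbonyl)-4-oxochroman-2-yl]-3-methylbutanoic acid
Conditions: LiOH (3.0 equiv), THF/H2O (3:1), 0 °C, stopped near 50% lactone conversion; then 1 M HCl to pH 4, 0 °C
Reagents that add atoms: lithium hydroxide (23), [Li+].[OH-]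
Why: Saponification; after deprotonation of the two phenols, hydroxide attacks the unhindered lactone carbonyl far faster than the methyl esters on the fully substituted C2, and stopping at half conversion gives the mono-opened hydroxy acid statistically (recovered bis-lactone and diacid are recycled) without touching any stereocentre.

## Compound list

1 | 1-(2,6-dihydroxyphenyl)ethan-1-one (2,6-dihydroxyacetophenone) | CC(=O)c1c(O)cccc1O | starting material
2 | N-iodosuccinimide | O=C1CCC(=O)N1I | starting material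
3 | 1-(2,6-dihydroxy-3-iodophenyl)ethan-1-one | CC(=O)c1c(O)ccc(I)c1O | intermediate
4 | 1-[2,6-dihydroxy-3-(4,4,5,5-tetramethyl-1,3,2-dioxaborolan-2-yl)phenyl]ethan-1-one | CC(=O)c1c(O)ccc(B2OC(C)(C)C(C)(C)O2)c1O | intermediate
5 | 1,1'-(2,2',4,4'-tetrahydroxy-[1,1'-biphenyl]-3,3'-diyl)di(ethan-1-one) | CC(=O)c1c(O)ccc(-c2ccc(O)c(C(C)=O)c2O)c1O | intermediate
6 | 2,2-dimethoxypropane | COC(C)(C)OC | starting material
7 | 1,1'-(3,9-dihydroxy-6,6-dimethyldibenzo[d,f][1,3]dioxepine-4,8-diyl)di(ethan-1-one) | CC(=O)c1c(O)ccc2-c3ccc(O)c(C(C)=O)c3OC(C)(C)Oc12 | intermediate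
8 | triphenylphosphine | c1ccc(cc1)P(c1ccccc1)c1ccccc1 | starting material
9 | 1,1'-(3,9-dihydroxy-6,6-dimethyldibenzo[d,f][1,3]dioxepine-4,8-diyl)bis(2-bromoethan-1-one) | O=C(CBr)c1c(O)ccc2-c3ccc(O)c(C(=O)CBr)c3OC(C)(C)Oc12 | intermediate
10 | [(3,9-dihydroxy-6,6-dimethyldibenzo[d,f][1,3]dioxepine-4,8-diyl)bis(2-oxoethane-2,1-diyl)]bis(triphenylphosphonium) dibromide | [Br-].[Br-].O=C(C[P+](c1ccccc1)(c1ccccc1)c1ccccc1)c1c(O)ccc2-c3ccc(O)c(C(=O)C[P+](c4ccccc4)(c4ccccc4)c4ccccc4)c3OC(C)(C)Oc12 | intermediate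
11 | 1,1'-(3,9-dihydroxy-6,6-dimethyldibenzo[d,f][1,3]dioxepine-4,8-diyl)bis[2-(triphenyl-λ5-phosphanylidene)ethan-1-one] | O=C(C=P(c1ccccc1)(c1ccccc1)c1ccccc1)c1c(O)ccc2-c3ccc(O)c(C(=O)C=P(c4ccccc4)(c4ccccc4)c4ccccc4)c3OC(C)(C)Oc12 | intermediate
12 | 4-methylfuran-2(5H)-one | CC1=CC(=O)OC1 | starting material
13 | trimethylsilyl trifluoromethanesulfonate | C[Si](C)(C)OS(=O)(=O)C(F)(F)F | starting material
14 | trimethyl[(4-methylfuran-2-yl)oxy]silane | Cc1coc(O[Si](C)(C)C)c1 | intermediate
15 | methyl glyoxylate (methyl 2-oxoacetate) | COC(=O)C=O | starting material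
16 | methyl (2R)-2-[(2R)-3-methyl-5-oxo-2,5-dihydrofuran-2-yl]-2-[(trimethylsilyl)oxy]acetate | COC(=O)[C@H](O[Si](C)(C)C)[C@@H]1OC(=O)C=C1C | intermediate
17 | methyl (2R)-2-hydroxy-2-[(2R)-3-methyl-5-oxo-2,5-dihydrofuran-2-yl]acetate | COC(=O)[C@H](O)[C@@H]1OC(=O)C=C1C | intermediate
18 | methyl (2R)-2-hydroxy-2-[(2R,3S)-3-methyl-5-oxooxolan-2-yl]acetate | COC(=O)[C@H](O)[C@@H]1OC(=O)C[C@@H]1C | intermediate
19 | methyl 2-[(2R,3S)-3-methyl-5-oxooxolan-2-yl]-2-oxoacetate | COC(=O)C(=O)[C@@H]1OC(=O)C[C@@H]1C | intermediate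
20 | dimethyl 4,4'-(3,9-dihydroxy-6,6-dimethyldibenzo[d,f][1,3]dioxepine-4,8-diyl)bis{2-[(2R,3S)-3-methyl-5-oxooxolan-2-yl]-4-oxobut-2-enoate} (E/Z mixture) | COC(=O)C(=CC(=O)c1c(O)ccc2-c3ccc(O)c(C(=O)C=C(C(=O)OC)[C@@H]4OC(=O)C[C@@H]4C)c3OC(C)(C)Oc12)[C@@H]1OC(=O)C[C@@H]1C | intermediate
21 | dimethyl (2S,2'S)-5,5'-(propane-2,2-diyldioxy)-2,2'-bis[(2R,3S)-3-methyl-5-oxooxolan-2-yl]-4,4'-dioxo-[6,6'-bichromane]-2,2'-dicarboxylate | COC(=O)[C@@]1([C@@H]2OC(=O)C[C@@H]2C)CC(=O)c2c(ccc3c2OC(C)(C)Oc2c-3ccc3c2C(=O)C[C@@](C(=O)OC)([C@@H]2OC(=O)C[C@@H]2C)O3)O1 | intermediate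
22 | dimethyl (2S,2'S)-5,5'-dihydroxy-2,2'-bis[(2R,3S)-3-methyl-5-oxooxolan-2-yl]-4,4'-dioxo-[6,6'-bichromane]-2,2'-dicarboxylate | COC(=O)[C@@]1([C@@H]2OC(=O)C[C@@H]2C)CC(=O)c2c(ccc(-c3ccc4c(c3O)C(=O)C[C@@](C(=O)OC)([C@@H]3OC(=O)C[C@@H]3C)O4)c2O)O1 | intermediate
23 | lithium hydroxide | [Li+].[OH-] | starting material
24 | (3S,4R)-4-hydroxy-4-[(2S)-5-hydroxy-6-{(2S)-5-hydroxy-2-(methoxycarbonyl)-2-[(2R,3S)-3-methyl-5-oxooxolan-2-yl]-4-oxochroman-6-yl}-2-(methoxycarbonyl)-4-oxochroman-2-yl]-3-methylbutanoic acid (CNP0517857.1) | COC(=O)[C@@]1([C@H](O)[C@@H](C)CC(=O)O)CC(=O)c2c(ccc(-c3ccc4c(c3O)C(=O)C[C@@](C(=O)OC)([C@@H]3OC(=O)C[C@@H]3C)O4)c2O)O1 | target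

## Step count and risks

Total steps: 10. Longest linear sequence: 6 (steps 1, 2, 3, 4, 9, 10; the branch 5, 6, 7, 8, 9, 10 is equally long).

**Step 9 is the most likely to fail.** The hindered ketone of 19 may olefinate slowly, its lactone centre may epimerise on prolonged heating, and the substrate-controlled facial selectivity at C2 is predicted from a model, not demonstrated. The fallback sets out from 7 and 19 and comes back to the route at 20. Compound 7 is persilylated (TMSOTf, Et3N) to the tetrakis(trimethylsilyl) bis(enol silane) F1. F1 is added to 19 at −78 °C under BF3·OEt2 (Mukaiyama aldol), giving after aqueous work-up the bis(tertiary aldol) F2. F2 is dehydrated with catalytic TsOH in PhMe at 50 °C to bis-enone 20. Here 20 is isolated and cyclised under reagent control with a quinine- or quinidine-derived bifunctional squaramide (the pseudoenantiomer matched to the substrate bias), then treated with TFA/H2O to give 22.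

**Step 10 is the second risk.** It is a statistical desymmetrisation that gives a three-component mixture, and the hydroxy acid can relactonise on acidification. The fallback sets out from 22 and comes back at 24. Both lactones are opened with excess LiOH at 0 °C and the product is isolated at pH 5 as the bis(seco acid) F3. F3 is then partly relactonised under mild acid (catalytic TsOH, CH2Cl2, 0 °C, followed by HPLC), which is the lactonisation of the biosynthetic seco acid. Recovered F3 is resubmitted and over-lactonised 22 is reopened, so material is funnelled to 24.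

**Step 2 is the third risk.** The free polyphenolic iodide may undergo protodeiodination or protodeboronation, or bind palladium. The fallback sets out from 3 and comes back at 5. Both phenols are protected (NaH, MOMCl, DMF) to give the bis(methoxymethyl) ether F4. F4 is dimerised by Ullmann reductive homocoupling (activated copper powder, DMF, 110 °C) to the tetrakis(methoxymethyl) biaryl F5. F5 is deprotected with HCl in MeOH to 5.

Further compounds
F1 | step 9 | 4,8-bis[1-(trimethylsilyloxy)ethenyl]-6,6-dimethyl-3,9-bis(trimethylsilyloxy)dibenzo[d,f][1,3]dioxepine | C=C(O[Si](C)(C)C)c1c(O[Si](C)(C)C)ccc2-c3ccc(O[Si](C)(C)C)c(C(=C)O[Si](C)(C)C)c3OC(C)(C)Oc12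
F2 | step 9 | dimethyl 4,4'-(3,9-dihydroxy-6,6-dimethyldibenzo[d,f][1,3]dioxepine-4,8-diyl)bis{2-hydroxy-2-[(2R,3S)-3-methyl-5-oxooxolan-2-yl]-4-oxobutanoate} (epimers at the tertiary carbinols) | COC(=O)C(O)(CC(=O)c1c(O)ccc2-c3ccc(O)c(C(=O)CC(O)(C(=O)OC)[C@@H]4OC(=O)C[C@@H]4C)c3OC(C)(C)Oc12)[C@@H]1OC(=O)C[C@@H]1C
F3 | step 10 | (3S,3'S,4R,4'R)-4,4'-[(2S,2'S)-5,5'-dihydroxy-2,2'-bis(methoxycarbonyl)-4,4'-dioxo-[6,6'-bichromane]-2,2'-diyl]bis(4-hydroxy-3-methylbutanoic acid) | COC(=O)[C@@]1([C@H](O)[C@@H](C)CC(=O)O)CC(=O)c2c(ccc(-c3ccc4c(c3O)C(=O)C[C@@](C(=O)OC)([C@H](O)[C@@H](C)CC(=O)O)O4)c2O)O1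
F4 | step 2 | 1-[3-iodo-2,6-bis(methoxymethoxy)phenyl]ethan-1-one | CC(=O)c1c(OCOC)ccc(I)c1OCOC
F5 | step 2 | 1,1'-[2,2',4,4'-tetrakis(methoxymethoxy)-[1,1'-biphenyl]-3,3'-diyl]di(ethan-1-one) | CC(=O)c1c(OCOC)ccc(-c2ccc(OCOC)c(C(C)=O)c2OCOC)c1OCOC
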